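## Structural features

The target is a germacranolide: a ten-membered carbocycle C1–C10 fused trans at C7–C8 to an α-methylene-γ-butyrolactone (ring oxygen on C8, carbonyl C12, exocyclic C11=C13). The carbocycle holds two E-configured trisubstituted alkenes in a 1,5-relationship, C1=C10 (methyl C14 on C10) and C4=C5 (acyloxymethyl C15 on C4). This makes the ring liable to Cope rearrangement on heating and to transannular cyclisation under acid. Three stereocentres are contiguous, C6 (R, isovalerate), C7 (R) and C8 (S, lactone oxygen), with H6/H7 and H7/H8 both trans. The fourth, the free carbinol C3 (R), is separated from them by C4=C5 on one side and C1=C10 on the other. Five oxygen functions must be told apart: O3 stays free, O6 and O15 carry 3-methylbutanoates, and O8 with C12 forms the lactone. The fragile elements are the α-methylene lactone (Michael acceptor, sensitive to hydride and base), the allylic esters (acyl migration O15→O3 and O6→O8), the C7 centre next to any C6 carbonyl, and the C11=C13 alkene, which can slip into conjugation. The real difficulty is closing the strained E,E-cyclodecadiene with control of C6 and finishing with the correct acylation pattern. The key step uses the fact that C10(C14)=C1–C2–C3(OH) is a homoallylic alcohol on an E-trisubstituted alkene: this maps onto syn methyl–metal addition across a C10≡C1 terminal alkyne, then attack of C1 on the CH2 (C2) of a C2–C3 epoxide whose C3 comes from the chiral pool.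

## Logic of the disconnections

36 ⇒ 33. The acyl–oxygen bond O8–C12 is cut and C12 is lowered to the alcohol level. The α-methylene lactone is the most electrophilic group in the molecule, so it is made last, which lets every earlier step use hydrides and organometallics. The demand is an oxidant that takes the primary allylic C12–OH and the derived lactol but leaves the secondary allylic C3–OH.

33 ⇒ 32 ⇒ 31. The two ester C–O bonds at O6 and O15 are cut and O3, O8 and O12 are returned to one kind of silyl ether. One acylation and one fluoride step then differentiate all five oxygens. The demand is desilylation without acyl migration or acid-induced transannular reaction.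

31 ⇒ 30 ⇒ 28. The C4–C15 bond is cut, then C4–I and C5–H, which traces the E-alkene and its hydroxymethyl group to a ring alkyne flanked by the free O6. The geometry then comes from an anti addition directed by O6 and not from an olefination. The demands are aluminium on C4 (not C5), no loss of the O3 silyloxy group from the C4 alanate, and a cross-coupling run below the temperature at which the 1,5-diene rearranges.

28 ⇒ 26. The ring bond C5–C6 is cut between an sp carbon and a carbinol carbon. This opens the medium ring to a chain and closes it in the forward sense through a linear, unhindered nucleophile. The demands are high dilution, the correct face of the C6 aldehyde, and no epimerisation at C7.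

26 ⇒ 25 ⇒ 24 ⇒ 23 ⇒ 22 ⇒ 19 + 20. After oxidation-level and protecting-group changes at C6, C5 and O8, the C7–C8 bond is cut as a syn aldol. The C7/C8 pair, with the C11 unit in β,γ-relationship to C6, is the product of an α-selective aldol of a but-3-enoyl imide, so both centres come from one auxiliary. This is preferred to a β,γ-disubstituted allylboron reagent because the imide is made by routine steps and its facial control is predictable. The demands are reaction of the dienolate at C7 and an aldehyde partner that does not conjugate.

19 ⇒ 16 + 17, and 16 ⇒ 15 ⇒ 14 ⇒ 13. The N–C6 acyl bond is cut and C12 is traced to the conjugated carboxyl of an itaconate half-ester. C6, C7, C11, C12 and C13 then come from one cheap five-carbon acid. The demand is reduction of the free acid beside the ester without conjugating the alkene.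

20 ⇒ 12 ⇒ 11 ⇒ 10 ⇒ 9 ⇒ 8 ⇒ 7. The C4–C5 bond is cut (one-carbon homologation of a C4 aldehyde) and the oxygens at C3, C4 and C8 are re-protected. The demands are that the α-silyloxy aldehyde keeps its C3 configuration, that O4 is unmasked oxidatively beside two silyl ethers, and that O8 (primary) is unmasked by mild acid beside O3 (secondary).

7 ⇒ 3 + 4 + 2. The C1–C2 and C10–C14 bonds are cut, the strategic step. Eight of the fifteen skeletal carbons, the E alkene and the C3 carbinol come from three simple components with both chain ends differentiated. The demands are methyl on C10, syn addition, attack at the epoxide CH2, and alkenyl (not alkyl) transfer from aluminium.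

2 ⇒ 1. The benzylic ether C–O bond is cut to return to the chiral-pool epoxy alcohol; the stereocentre must not be touched.

## Other disconnections considered

Alternative 1: The cut is the ring bond C5–C6, with C4≡C5 standing in for the later E-alkene.
- **Forward step:** CrCl2 with catalytic NiCl2 would convert the C5 iodoalkyne of open-chain aldehyde A2 into an alkynylchromium species of trivalent chromium, which adds to the C6 aldehyde and closes cyclodecenynol A1.
- **For:** The ring closes through a linear sp unit, which eases transannular strain. The chromium reagent tolerates silyl ethers, alkenes and the epimerisable C7 centre. The alkyne with the new O6 is the handle needed for anti hydroalumination to the C4=C5 alkene carrying C15.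
- **Against:** C6 is created during ring closure with no reagent to steer it, so its configuration rests on a Felkin-type preference inside a medium-ring transition state. High dilution and a large excess of a toxic chromium salt are needed, and the cycloalkyne is strained.
- **Structure:** It builds one ring, one C–C bond and one stereocentre; the chosen key step builds no ring, two C–C bonds and a stereodefined alkene. On skeletal impact this alternative is the better, because the medium ring is the hardest feature.
- **Mechanism:** A substrate-controlled carbonyl addition stands against a stereospecific carbometalation and SN2 opening; on predictability the chosen step is the better.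
- **Step economy:** Equal. The two cuts are not exclusive: A1 and A2 are the same structures as 28 and 26, and the chosen plan uses this closure at step 18 after the three-component coupling has supplied C8–C4.

Alternative 2: The cut is the C4=C5 double bond, formed by ring-closing metathesis inside eleven-membered macrolactone A4. In A4, O6 is esterified by the C15 carboxyl of an acrylate whose α-carbon is C4, and C6 carries the C5 vinyl group.
- **Forward step:** Second-generation Grubbs catalyst would join C4 and C5 with loss of ethylene and give butenolide-bridged carbocycle A3, whose lactone is later reduced to the O6/O15 diol.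
- **For:** The five-membered tether can only hold C15 and C6 cis, so the ring-E geometry of C4=C5 follows from constitution. C15 arrives in the tether, so no iodine or tin chemistry is needed. C6 can be set in an open-chain precursor with a chiral reagent, and no chromium is used.
- **Against:** The reacting alkenes are a 1,1-disubstituted acrylate and a vinyl group on a hindered carbinol, and the substrate also contains C11=C13 and C1=C10. A ruthenium carbene on C5 can reach C10 through C6–C9 and close a cyclohexene, a kinetically easy diversion that would cut the chain. The product is a strained bridged bicycle, and a macrolactonisation must precede the metathesis.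
- **Structure:** Two rings and one C=C bond form at once. It is the better on control of the C4=C5 geometry and of C6, and the equal of the chosen plan for the C8–C4 chain, which the same coupling could supply.
- **Mechanism:** Reversible metathesis with competing alkene partners stands against a hydroxyl-directed anti hydroalumination; neither is free of risk.
- **Step economy:** Metathesis and lactone reduction replace ring closure, hydroalumination–iodination and hydroxymethylation, but an esterification/macrolactonisation and a separate construction of the C6 vinyl carbinol are added. The count is expected to be about equal.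

Alternative 3: The cut is C6–C7, formed by [2,3]-Wittig rearrangement of thirteen-membered diallylic ether A6, in which oxygen links C6 and C13.
- **Forward step:** n-BuLi (two equivalents, the first for the C15 hydroxyl) would deprotonate C6. The carbanion attacks C7 with cleavage of O–C13, which contracts the ring, frees O6 and leaves C11=C13 exocyclic, giving diol A5.
- **For:** A concerted five-membered transition state forms C6–C7 and both stereocentres at once. A thirteen-membered ether should close more easily than a ten-membered carbocycle. A5 is the same structure as 31, so chromium, aluminium hydride and tin chemistry would all be avoided; on end-game economy it is the better.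
- **Against:** Both CH2 groups on the ether oxygen (C6 and C13) are allylic, so the site of deprotonation is not secured, and a [1,2]-shift competes. The induction at C6 and C7 depends on the C7=C11 geometry (the acyclic rule asks for C8 trans to C13) and on ring conformation, with C8 as the only nearby control element. Two trisubstituted allylic ether alkenes must be made stereoselectively first and joined by a macro-etherification.
- **Structure:** One C–C bond, two stereocentres and a ring contraction; it is the better on stereocentres set per step.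
- **Mechanism:** A sigmatropic shift under conformational control stands against an auxiliary-controlled aldol (C7, C8) plus a substrate-controlled addition (C6). The chosen plan keeps C7/C8 under external control; the alternative sets C6 and C7 together but with less certain induction.
- **Step economy:** Shorter after the ring exists and longer before it, so about equal overall. The C10(C14)=C1–C2–C3 part of A6 could again come from the same three-component coupling.

Key step: step 2

Remark on the chemistry: atoms carry germacrane locants (C1–C15); TBS = tert-butyldimethylsilyl, PMB = 4-methoxybenzyl.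

Remark on the chemistry: the target is read as 3R,6R,7R,8S with E geometry at C1=C10 and C4=C5 (O3, O6, O8 and H7 on one face; H6 and H8 on the other).

Remark on the chemistry: the three-component coupling needs no structural correction, since opening the (S)-glycidol-derived epoxide at its CH2 gives the 3R carbinol (the glycidyl ether is labelled R by a priority change only). The ether group on the epoxide partner is changed to PMB, because O4 must be unmasked first beside silyl ethers at O3 and O8, which a tert-butyldiphenylsilyl ether would not allow. The alkynol partner keeps its TBS ether and is bought as such.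

## Route

Step 1
Reactants: 1 (S)-glycidol
Product: 2 (R)-2-{[(4-methoxybenzyl)oxy]methyl}oxirane
Conditions: NaH, PMBCl, Bu4NI (cat.), THF/DMF, 0 °C → rt
Reagents that add atoms: 4-methoxybenzyl chloride, COc1ccc(CCl)cc1
Why: Williamson etherification of the primary alkoxide; the stereocentre is not a reacting centre and a Payne shift of glycidol only regenerates the same enantiomer, so the configuration is kept.

Step 2
Reactants: 3 4-(tert-butyldimethylsilyloxy)but-1-yne; 4 trimethylaluminium; 2 (R)-2-{[(4-methoxybenzyl)oxy]methyl}oxirane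
Product: 7 (2R,4E)-7-(TBSO)-1-(PMBO)-5-methylhept-4-en-2-ol, via alkenyldimethylalane 5 (not isolated), via lithium alkenylalanate 6 (not isolated)
Conditions: Me3Al (2 equiv), Cp2ZrCl2 (cat.), CH2Cl2, 0 °C → rt; volatiles removed in vacuo; hexane, n-BuLi (1 equiv), 0 °C; 2 in Et2O, 0 °C → rt; aq. potassium sodium tartrate
Reagents that add atoms: none
Why: Zirconium-catalysed methylalumination (Negishi carboalumination) of terminal alkyne 3 should add methyl and metal syn across C10≡C1, with methyl on the internal carbon C10 and aluminium on C1, so that C9 and the metal are trans and the E geometry of C1=C10 is fixed in alane 5. n-BuLi converts the weakly nucleophilic alane into lithium alanate 6, from which the sp2 alkenyl group is transferred in preference to methyl or butyl. The alanate should open epoxide 2 by SN2 attack at the unsubstituted carbon C2 with retention of alkene geometry, forming C1–C2; the closest known reaction type is the opening of terminal epoxides by alkenylalanates obtained from carboalumination. No ring is closed and no stereocentre is created: C3 comes from 1 and is not a reacting centre, so its configuration is carried over. The selectivities needed are methyl delivery to C10 (secured by the terminal alkyne), syn addition (inherent in the four-centre carbometalation), attack at the terminal epoxide carbon (secured by sterics and by coordination of lithium or aluminium to the two oxygens of 2), and alkenyl over alkyl transfer. Excess Me3Al is removed before n-BuLi is added so that no tetraalkylalanate competes for 2.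

Step 3
Reactants: 7 (2R,4E)-7-(TBSO)-1-(PMBO)-5-methylhept-4-en-2-ol
Product: 8 (2R,4E)-2,7-bis(TBSO)-1-(PMBO)-5-methylhept-4-ene
Conditions: TBSCl, imidazole, DMF, 0 °C → rt
Reagents that add atoms: tert-butyldimethylsilyl chloride, CC(C)(C)[Si](C)(C)Cl
Why: Imidazole-promoted silylation of the secondary C3 alcohol; O4 and O8 are already capped, so no regiochemical issue arises.

Step 4
Reactants: 8 (2R,4E)-2,7-bis(TBSO)-1-(PMBO)-5-methylhept-4-ene
Product: 9 (2R,4E)-2,7-bis(TBSO)-5-methylhept-4-en-1-ol
Conditions: DDQ, CH2Cl2/pH 7 phosphate buffer, 0 °C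
Reagents that add atoms: none
Why: Oxidative cleavage of the electron-rich benzyl ether through a benzylic oxocarbenium ion that water hydrolyses; silyl ethers and the trisubstituted alkene are inert and the buffer prevents acid-induced silyl loss or migration.

Step 5
Reactants: 9 (2R,4E)-2,7-bis(TBSO)-5-methylhept-4-en-1-ol
Product: 10 (2R,4E)-2,7-bis(TBSO)-5-methylhept-4-enal
Conditions: Dess–Martin periodinane, NaHCO3, CH2Cl2, 0 °C → rt; used crude
Reagents that add atoms: none
Why: Dess–Martin oxidation under buffered, non-basic conditions should give the α-silyloxy aldehyde without epimerisation at C3.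

Step 6
Reactants: 10 (2R,4E)-2,7-bis(TBSO)-5-methylhept-4-enal
Product: 11 (3R,5E)-3,8-bis(TBSO)-6-methyloct-5-en-1-yne
Conditions: dimethyl (1-diazo-2-oxopropyl)phosphonate, K2CO3, MeOH, 0 °C → rt
Reagents that add atoms: dimethyl (1-diazo-2-oxopropyl)phosphonate, CC(=O)C(=[N+]=[N-])P(=O)(OC)OC
Why: Ohira–Bestmann (Seyferth–Gilbert) homologation: the diazomethylphosphonate anion formed in methanol adds to the aldehyde, phosphate is lost, and the alkylidene carbene rearranges to the terminal alkyne, adding C5. Mild carbonate at low temperature should leave C3 intact.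

Step 7
Reactants: 11 (3R,5E)-3,8-bis(TBSO)-6-methyloct-5-en-1-yne
Product: 12 (3E,6R)-6-(TBSO)-3-methyloct-3-en-7-yn-1-ol
Conditions: (±)-camphor-10-sulfonic acid (cat.), MeOH/CH2Cl2, 0 °C
Reagents that add atoms: none
Why: Acid-catalysed methanolysis removes the unhindered primary silyl ether at O8 much faster than the secondary, propargylic one at O3.

Step 8
Reactants: 13 4-methyl hydrogen itaconate (4-methoxy-2-methylidene-4-oxobutanoic acid)
Product: 14 methyl 3-(hydroxymethyl)but-3-enoate
Conditions: BH3·SMe2, THF, 0 °C; MeOH then water; used directly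
Reagents that add atoms: none
Why: Borane reduces the free carboxylic acid (through an acyloxyborane) faster than it attacks the methyl ester or hydroborates the electron-poor 1,1-disubstituted alkene, bringing C12 to the alcohol level; immediate silylation forestalls lactonisation.

Step 9
Reactants: 14 methyl 3-(hydroxymethyl)but-3-enoate
Product: 15 methyl 3-[(TBSO)methyl]but-3-enoate
Conditions: TBSCl, imidazole, CH2Cl2, 0 °C → rt
Reagents that add atoms: tert-butyldimethylsilyl chloride, CC(C)(C)[Si](C)(C)Cl
Why: Standard silylation of a primary allylic alcohol.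

Step 10
Reactants: 15 methyl 3-[(TBSO)methyl]but-3-enoate
Product: 16 3-[(TBSO)methyl]but-3-enoic acid
Conditions: LiOH, THF/H2O, 0 °C → rt; cold 1 M HCl to pH 4
Reagents that add atoms: water (delivered as LiOH/H2O), O
Why: Saponification of an unhindered methyl ester; hydrolysis at low temperature should outrun base-induced migration of C11=C13 into conjugation, and the carboxylate formed is no longer prone to it.

Step 11
Reactants: 16 3-[(TBSO)methyl]but-3-enoic acid; 17 (R)-4-benzyl-1,3-oxazolidin-2-one
Product: 19 (R)-4-benzyl-3-{3-[(TBSO)methyl]but-3-enoyl}-1,3-oxazolidin-2-one, via mixed pivalic anhydride 18 (not isolated)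
Conditions: t-BuCOCl, Et3N, THF, −20 °C; then 17, LiCl, −20 °C → rt
Reagents that add atoms: none
Why: N-Acylation through a mixed anhydride; the oxazolidinone, activated by LiCl and Et3N, attacks the less hindered carbonyl of 18, and the conditions are too mild to conjugate the alkene.

Step 12
Reactants: 12 (3E,6R)-6-(TBSO)-3-methyloct-3-en-7-yn-1-ol
Product: 20 (3E,6R)-6-(TBSO)-3-methyloct-3-en-7-ynal
Conditions: Dess–Martin periodinane, NaHCO3, CH2Cl2, 0 °C; used at once
Reagents that add atoms: none
Why: Buffered Dess–Martin oxidation gives the β,γ-unsaturated aldehyde without moving C1=C10 into conjugation.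

Step 13
Reactants: 19 (R)-4-benzyl-3-{3-[(TBSO)methyl]but-3-enoyl}-1,3-oxazolidin-2-one; 20 (3E,6R)-6-(TBSO)-3-methyloct-3-en-7-ynal
Product: 22 (R)-4-benzyl-3-{(2R,3S,5E,8R)-8-(TBSO)-2-[3-(TBSO)prop-1-en-2-yl]-3-hydroxy-5-methyldec-5-en-9-ynoyl}-1,3-oxazolidin-2-one, via Z-boron enolate 21 (not isolated)
Conditions: Bu2BOTf, i-Pr2NEt, CH2Cl2, −78 → 0 °C; 20, −78 → −20 °C; pH 7 buffer, MeOH, H2O2, 0 °C
Reagents that add atoms: none
Why: Evans syn aldol: soft enolisation gives Z-dienolate 21, which reacts at its α-carbon C7 through a closed Zimmerman–Traxler chair on the face away from the benzyl group of the R auxiliary. C7 (R) and C8 (S) are set together, with O8 and the C11 unit syn along C6–C9 as the trans lactone requires. Boron dienolates are α-selective, so C11=C13 stays out of conjugation.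

Step 14
Reactants: 22 aldol adduct (as named in step 13)
Product: 23 (R)-4-benzyl-3-{(2R,3S,5E,8R)-3,8-bis(TBSO)-2-[3-(TBSO)prop-1-en-2-yl]-5-methyldec-5-en-9-ynoyl}-1,3-oxazolidin-2-one
Conditions: TBSOTf, 2,6-lutidine, CH2Cl2, −78 → 0 °C
Reagents that add atoms: tert-butyldimethylsilyl trifluoromethanesulfonate, CC(C)(C)[Si](C)(C)OS(=O)(=O)C(F)(F)F
Why: Silyl triflate with a hindered pyridine base silylates the secondary C8 alcohol without retro-aldol or epimerisation at C7.

Step 15
Reactants: 23 silylated aldol adduct (as named in step 14)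
Product: 24 (2S,3S,5E,8R)-3,8-bis(TBSO)-2-[3-(TBSO)prop-1-en-2-yl]-5-methyldec-5-en-9-yn-1-ol
Conditions: LiBH4, MeOH (1 equiv), THF, 0 °C
Reagents that add atoms: none
Why: Reductive cleavage of the N-acyl oxazolidinone at the exocyclic carbonyl gives the C6 primary alcohol and releases the auxiliary; alkyne, alkenes and silyl ethers are inert, and the descriptor at C7 changes by priority only.

Step 16
Reactants: 24 (2S,3S,5E,8R)-3,8-bis(TBSO)-2-[3-(TBSO)prop-1-en-2-yl]-5-methyldec-5-en-9-yn-1-ol
Product: 25 (2S,3S,5E,8R)-3,8-bis(TBSO)-2-[3-(TBSO)prop-1-en-2-yl]-10-iodo-5-methyldec-5-en-9-yn-1-ol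
Conditions: N-iodosuccinimide, AgNO3 (cat.), acetone, rt, dark
Reagents that add atoms: N-iodosuccinimide, O=C1CCC(=O)N1I
Why: Silver-catalysed iodination of the terminal alkyne C–H through a silver acetylide; the neutral conditions should spare the alkenes and the free primary alcohol.

Step 17
Reactants: 25 iodoalkynol (as named in step 16)
Product: 26 (2R,3S,5E,8R)-3,8-bis(TBSO)-2-[3-(TBSO)prop-1-en-2-yl]-10-iodo-5-methyldec-5-en-9-ynal
Conditions: Dess–Martin periodinane, NaHCO3, CH2Cl2, 0 °C → rt; used at once
Reagents that add atoms: none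
Why: Buffered Dess–Martin oxidation gives the C6 aldehyde without epimerising C7 or conjugating C11=C13; the iodoalkyne is inert.

Step 18
Reactants: 26 iodoalkyne aldehyde (as named in step 17)
Product: 28 (1S,4R,6E,9S,10S)-4,9-bis(TBSO)-10-[3-(TBSO)prop-1-en-2-yl]-7-methylcyclodec-6-en-2-yn-1-ol, via alkynylchromium dichloride 27 (not isolated)
Conditions: CrCl2 (excess), NiCl2 (cat.), THF, rt, slow addition at high dilution
Reagents that add atoms: none
Why: Nozaki–Hiyama–Kishi cyclisation: divalent chromium inserts into the C5–I bond to give alkynylchromium 27 (trivalent chromium), which adds only to the aldehyde and closes the ten-membered ring through its linear sp carbon. The new C6 centre is expected to arise by Felkin–Anh attack anti to the C8 branch on C7, which places O6 syn to the C11 unit (6S in 28, the 6R centre of the target once the Stille coupling changes the priorities).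

Step 19
Reactants: 28 cyclodecenynol (as named in step 18)
Product: 30 (1S,2Z,4R,6E,9S,10S)-4,9-bis(TBSO)-10-[3-(TBSO)prop-1-en-2-yl]-3-iodo-7-methylcyclodeca-2,6-dien-1-ol, via cyclic alkenylalanate 29 (not isolated)
Conditions: NaAlH2(OCH2CH2OMe)2, THF, 0 °C → rt; EtOAc, 0 °C; I2, THF, −78 → −20 °C; aq. Na2S2O3 and potassium sodium tartrate
Reagents that add atoms: iodine, II
Why: The aluminium alkoxide at O6 delivers hydride to the proximal alkyne carbon C5 and places aluminium on C4 in five-membered alanate 29 (anti hydroalumination of a propargylic alcohol). Iodine then replaces the C–Al bond with retention, so C3 and C6 are trans across C4=C5, which is the E ring geometry of the target. Low temperature should suppress elimination of the O3 silyloxy group.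

Step 20
Reactants: 30 vinyl iodide (as named in step 19)
Product: 31 (1R,2E,4R,6E,9S,10S)-4,9-bis(TBSO)-10-[3-(TBSO)prop-1-en-2-yl]-3-(hydroxymethyl)-7-methylcyclodeca-2,6-dien-1-ol
Conditions: Bu3SnCH2OH, Pd(PPh3)4 (cat.), dioxane, 70 °C, degassed
Reagents that add atoms: (tributylstannyl)methanol, CCCC[Sn](CCCC)(CCCC)CO
Why: Stille coupling: oxidative addition of zerovalent palladium into the C4–I bond, transfer of the hydroxymethyl group from tin and reductive elimination form C4–C15 with retention of the alkene geometry.

Step 21
Reactants: 31 diol (as named in step 20)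
Product: 32 6,15-bis(3-methylbutanoate) of 31 [(1R,2E,4R,6E,9S,10S)-4,9-bis(TBSO)-10-[3-(TBSO)prop-1-en-2-yl]-7-methyl-3-{[(3-methylbutanoyl)oxy]methyl}cyclodeca-2,6-dien-1-yl 3-methylbutanoate]
Conditions: 3-methylbutanoic anhydride, Et3N, 4-(dimethylamino)pyridine (cat.), CH2Cl2, 0 °C → rt
Reagents that add atoms: 3-methylbutanoic anhydride, CC(C)CC(=O)OC(=O)CC(C)C
Why: Nucleophilic-catalysed acylation of the two free hydroxyls (O6 secondary allylic, O15 primary allylic); O3, O8 and O12 are silylated, so one step installs both esters.

Step 22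
Reactants: 32 bis-ester (as named in step 21)
Product: 33 (1R,2E,4R,6E,9S,10R)-4,9-dihydroxy-10-(3-hydroxyprop-1-en-2-yl)-7-methyl-3-{[(3-methylbutanoyl)oxy]methyl}cyclodeca-2,6-dien-1-yl 3-methylbutanoate
Conditions: HF·pyridine, pyridine, THF, 0 °C → rt
Reagents that add atoms: none
Why: Fluoride cleaves the three silyl ethers; the buffered, weakly acidic medium should avoid the acyl migrations (O15→O3, O6→O8) that basic fluoride would invite and is too mild to ionise the allylic esters or trigger transannular cyclisation.

Step 23
Reactants: 33 triol (as named in step 22)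
Product: 36 target CNP0317194.1 [(3R,6R,7R,8S)-3-hydroxy-6,15-bis(3-methylbutanoyloxy)germacra-1(10)E,4E,11(13)-trien-12,8-olide], via hydroxy enal 34 (not isolated), via lactol 35 (not isolated)
Conditions: PhI(OAc)2 (2.5 equiv), (2,2,6,6-tetramethylpiperidin-1-yl)oxyl (cat.), CH2Cl2, rt
Reagents that add atoms: none
Why: Oxoammonium-mediated oxidative lactonisation of a 1,4-diol: the primary allylic C12 alcohol is oxidised to enal 34, O8 adds to give lactol 35, and a second oxidation gives the α-methylene lactone. The oxidant is much slower with the secondary allylic C3 carbinol, which should stay free. The trans ring fusion is already fixed by C7 and C8.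

## Compound list

1 | (S)-glycidol | OC[C@H]1CO1 | starting material
2 | (R)-2-{[(4-methoxybenzyl)oxy]methyl}oxirane (PMB ether of (S)-glycidol) | COc1ccc(COC[C@H]2CO2)cc1 | intermediate
3 | 4-(tert-butyldimethylsilyloxy)but-1-yne | C#CCCO[Si](C)(C)C(C)(C)C | starting material
4 | trimethylaluminium | C[Al](C)C | starting material
5 | (E)-[4-(TBSO)-2-methylbut-1-en-1-yl]dimethylalane (formed in situ) | C/C(CCO[Si](C)(C)C(C)(C)C)=C\[Al](C)C | intermediate
6 | lithium butyl[(E)-4-(TBSO)-2-methylbut-1-en-1-yl]dimethylalanate (formed in situ) | [Li+].CCCC[Al-](C)(C)/C=C(\C)CCO[Si](C)(C)C(C)(C)C | intermediate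
7 | (2R,4E)-7-(TBSO)-1-(PMBO)-5-methylhept-4-en-2-ol | CC(C)(C)[Si](C)(C)OCC/C(C)=C/C[C@@H](O)COCc1ccc(OC)cc1 | intermediate
8 | (2R,4E)-2,7-bis(TBSO)-1-(PMBO)-5-methylhept-4-ene | CC(C)(C)[Si](C)(C)OCC/C(C)=C/C[C@@H](O[Si](C)(C)C(C)(C)C)COCc1ccc(OC)cc1 | intermediate
9 | (2R,4E)-2,7-bis(TBSO)-5-methylhept-4-en-1-ol | CC(C)(C)[Si](C)(C)OCC/C(C)=C/C[C@@H](O[Si](C)(C)C(C)(C)C)CO | intermediate
10 | (2R,4E)-2,7-bis(TBSO)-5-methylhept-4-enal | CC(C)(C)[Si](C)(C)OCC/C(C)=C/C[C@@H](O[Si](C)(C)C(C)(C)C)C=O | intermediate
11 | (3R,5E)-3,8-bis(TBSO)-6-methyloct-5-en-1-yne | CC(C)(C)[Si](C)(C)OCC/C(C)=C/C[C@@H](O[Si](C)(C)C(C)(C)C)C#C | intermediate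
12 | (3E,6R)-6-(TBSO)-3-methyloct-3-en-7-yn-1-ol | OCC/C(C)=C/C[C@@H](O[Si](C)(C)C(C)(C)C)C#C | intermediate
13 | 4-methyl hydrogen itaconate (4-methoxy-2-methylidene-4-oxobutanoic acid) | C=C(CC(=O)OC)C(=O)O | starting material
14 | methyl 3-(hydroxymethyl)but-3-enoate | C=C(CO)CC(=O)OC | intermediate
15 | methyl 3-[(TBSO)methyl]but-3-enoate | C=C(CO[Si](C)(C)C(C)(C)C)CC(=O)OC | intermediate
16 | 3-[(TBSO)methyl]but-3-enoic acid | C=C(CO[Si](C)(C)C(C)(C)C)CC(=O)O | intermediate
17 | (R)-4-benzyl-1,3-oxazolidin-2-one | O=C1N[C@H](Cc2ccccc2)CO1 | starting material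
18 | 3-[(TBSO)methyl]but-3-enoic pivalic anhydride (formed in situ) | C=C(CO[Si](C)(C)C(C)(C)C)CC(=O)OC(=O)C(C)(C)C | intermediate
19 | (R)-4-benzyl-3-{3-[(TBSO)methyl]but-3-enoyl}-1,3-oxazolidin-2-one | C=C(CO[Si](C)(C)C(C)(C)C)CC(=O)N1[C@H](Cc2ccccc2)COC1=O | intermediate
20 | (3E,6R)-6-(TBSO)-3-methyloct-3-en-7-ynal | O=CC/C(C)=C/C[C@@H](O[Si](C)(C)C(C)(C)C)C#C | intermediate
21 | (Z)-dibutylboron dienolate of 19 (formed in situ) | C=C(CO[Si](C)(C)C(C)(C)C)/C=C(\OB(CCCC)CCCC)N1[C@H](Cc2ccccc2)COC1=O | intermediate
22 | (R)-4-benzyl-3-{(2R,3S,5E,8R)-8-(TBSO)-2-[3-(TBSO)prop-1-en-2-yl]-3-hydroxy-5-methyldec-5-en-9-ynoyl}-1,3-oxazolidin-2-one | C=C(CO[Si](C)(C)C(C)(C)C)[C@@H](C(=O)N1[C@H](Cc2ccccc2)COC1=O)[C@@H](O)C/C(C)=C/C[C@@H](O[Si](C)(C)C(C)(C)C)C#C | intermediate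
23 | (R)-4-benzyl-3-{(2R,3S,5E,8R)-3,8-bis(TBSO)-2-[3-(TBSO)prop-1-en-2-yl]-5-methyldec-5-en-9-ynoyl}-1,3-oxazolidin-2-one | C=C(CO[Si](C)(C)C(C)(C)C)[C@@H](C(=O)N1[C@H](Cc2ccccc2)COC1=O)[C@@H](O[Si](C)(C)C(C)(C)C)C/C(C)=C/C[C@@H](O[Si](C)(C)C(C)(C)C)C#C | intermediate
24 | (2S,3S,5E,8R)-3,8-bis(TBSO)-2-[3-(TBSO)prop-1-en-2-yl]-5-methyldec-5-en-9-yn-1-ol | C=C(CO[Si](C)(C)C(C)(C)C)[C@@H](CO)[C@@H](O[Si](C)(C)C(C)(C)C)C/C(C)=C/C[C@@H](O[Si](C)(C)C(C)(C)C)C#C | intermediate
25 | (2S,3S,5E,8R)-3,8-bis(TBSO)-2-[3-(TBSO)prop-1-en-2-yl]-10-iodo-5-methyldec-5-en-9-yn-1-ol | C=C(CO[Si](C)(C)C(C)(C)C)[C@@H](CO)[C@@H](O[Si](C)(C)C(C)(C)C)C/C(C)=C/C[C@@H](O[Si](C)(C)C(C)(C)C)C#CI | intermediate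
26 | (2R,3S,5E,8R)-3,8-bis(TBSO)-2-[3-(TBSO)prop-1-en-2-yl]-10-iodo-5-methyldec-5-en-9-ynal | C=C(CO[Si](C)(C)C(C)(C)C)[C@@H](C=O)[C@@H](O[Si](C)(C)C(C)(C)C)C/C(C)=C/C[C@@H](O[Si](C)(C)C(C)(C)C)C#CI | intermediate
27 | C5 alkynylchromium dichloride derived from 26 (trivalent chromium; formed in situ) | C=C(CO[Si](C)(C)C(C)(C)C)[C@@H](C=O)[C@@H](O[Si](C)(C)C(C)(C)C)C/C(C)=C/C[C@@H](O[Si](C)(C)C(C)(C)C)C#C[Cr](Cl)Cl | intermediate
28 | (1S,4R,6E,9S,10S)-4,9-bis(TBSO)-10-[3-(TBSO)prop-1-en-2-yl]-7-methylcyclodec-6-en-2-yn-1-ol | C=C(CO[Si](C)(C)C(C)(C)C)[C@@H]1[C@@H](O[Si](C)(C)C(C)(C)C)C/C(C)=C/C[C@@H](O[Si](C)(C)C(C)(C)C)C#C[C@H]1O | intermediate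
29 | sodium bis(2-methoxyethoxy)alanate with aluminium bridging O6 and C4 in a five-membered ring (formed in situ) | [Na+].C=C(CO[Si](C)(C)C(C)(C)C)[C@@H]1[C@@H](O[Si](C)(C)C(C)(C)C)C/C(C)=C/C[C@@H](O[Si](C)(C)C(C)(C)C)/C2=C/[C@H]1O[Al-]2(OCCOC)OCCOC | intermediate
30 | (1S,2Z,4R,6E,9S,10S)-4,9-bis(TBSO)-10-[3-(TBSO)prop-1-en-2-yl]-3-iodo-7-methylcyclodeca-2,6-dien-1-ol | C=C(CO[Si](C)(C)C(C)(C)C)[C@@H]1[C@@H](O[Si](C)(C)C(C)(C)C)C/C(C)=C/C[C@@H](O[Si](C)(C)C(C)(C)C)/C(I)=C/[C@H]1O | intermediate
31 | (1R,2E,4R,6E,9S,10S)-4,9-bis(TBSO)-10-[3-(TBSO)prop-1-en-2-yl]-3-(hydroxymethyl)-7-methylcyclodeca-2,6-dien-1-ol | C=C(CO[Si](C)(C)C(C)(C)C)[C@@H]1[C@@H](O[Si](C)(C)C(C)(C)C)C/C(C)=C/C[C@@H](O[Si](C)(C)C(C)(C)C)/C(CO)=C/[C@H]1O | intermediate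
32 | (1R,2E,4R,6E,9S,10S)-4,9-bis(TBSO)-10-[3-(TBSO)prop-1-en-2-yl]-7-methyl-3-{[(3-methylbutanoyl)oxy]methyl}cyclodeca-2,6-dien-1-yl 3-methylbutanoate | C=C(CO[Si](C)(C)C(C)(C)C)[C@@H]1[C@@H](O[Si](C)(C)C(C)(C)C)C/C(C)=C/C[C@@H](O[Si](C)(C)C(C)(C)C)/C(COC(=O)CC(C)C)=C/[C@H]1OC(=O)CC(C)C | intermediate
33 | (1R,2E,4R,6E,9S,10R)-4,9-dihydroxy-10-(3-hydroxyprop-1-en-2-yl)-7-methyl-3-{[(3-methylbutanoyl)oxy]methyl}cyclodeca-2,6-dien-1-yl 3-methylbutanoate | C=C(CO)[C@@H]1[C@@H](O)C/C(C)=C/C[C@@H](O)/C(COC(=O)CC(C)C)=C/[C@H]1OC(=O)CC(C)C | intermediate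
34 | C12 aldehyde of 33 (hydroxy enal, formed in situ) | C=C(C=O)[C@@H]1[C@@H](O)C/C(C)=C/C[C@@H](O)/C(COC(=O)CC(C)C)=C/[C@H]1OC(=O)CC(C)C | intermediate
35 | C12 lactol (12-hydroxy-8,12-epoxide, either anomer, formed in situ) | C=C1C(O)O[C@H]2C/C(C)=C/C[C@@H](O)/C(COC(=O)CC(C)C)=C/[C@@H](OC(=O)CC(C)C)[C@H]12 | intermediate
36 | CNP0317194.1, (3R,6R,7R,8S)-3-hydroxy-6,15-bis(3-methylbutanoyloxy)germacra-1(10)E,4E,11(13)-trien-12,8-olide | C=C1C(=O)O[C@H]2C/C(C)=C/C[C@@H](O)/C(COC(=O)CC(C)C)=C/[C@@H](OC(=O)CC(C)C)[C@H]12 | target

## Step count and least certain steps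

Total step count: 23 (19 in the main line and 4 for imide 19). Longest linear sequence: 19 steps (steps 1–7 and 12–23, counted from 1).

Step 2 (key step). The alanate may transfer methyl or butyl in place of the alkenyl group, or react sluggishly, if residual Me3Al consumes n-BuLi or if the ether oxygens of 2 bind aluminium and promote Lewis-acid opening at C3. The fallback splits the coupling into two known operations. It sets out from 3 and 4: alane 5 is quenched with I2 to give (E)-tert-butyl[(4-iodo-3-methylbut-3-en-1-yl)oxy]dimethylsilane F1. Iodine–lithium exchange with t-BuLi (Et2O, −78 °C) gives the (E)-alkenyllithium F2, which with BF3·OEt2 at −78 °C should open 2 at its CH2 and return to the route at 7.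

Step 18. Facial selectivity at C6 may be poor, because the tether and not a reagent fixes the approach to the aldehyde. Intermolecular coupling competes if dilution is insufficient, and the aldehyde can epimerise at C7 if it is stored. The fallback replaces substrate control by reagent control. It sets out from 26: the cyclisation is run without regard to C6, and any C6 epimer of 28 (cyclodecenynol F3) is oxidised together with 28 by buffered Dess–Martin periodinane to cyclodecenynone F4. Corey–Bakshi–Shibata reduction of F4 with (S)-1-methyl-3,3-diphenyltetrahydro-1H,3H-pyrrolo[1,2-c][1,3,2]oxazaborole and catecholborane at −78 °C, in which the alkynyl arm acts as the small group, should return to the route at 28.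

Step 19. The O3 silyloxy group may be eliminated from the C4 alanate (allene formation), and the C–Al bond may be protonated before iodination, because the alanate is basic and sits β to a leaving group. The fallback avoids aluminium. It sets out from 28: ruthenium-catalysed anti hydrosilylation with Et3SiH and [Cp*Ru(MeCN)3]PF6 (CH2Cl2, 0 °C) is known to place silicon on the alkyne carbon distal to a propargylic hydroxyl, which should give C4 vinylsilane F5. Iododesilylation with N-iodosuccinimide in hexafluoroisopropanol at 0 °C, with retention, comes back to the route at 30.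

Step 20. Transmetalation of the hydroxymethyl group to palladium may be slow at the hindered trisubstituted iodide. Butyl transfer or Cope rearrangement of the 1,5-diene could then intervene at the temperature needed. The fallback brings in C15 as carbon monoxide near room temperature. It sets out from 30: carbonylation with CO (1 atm), PdCl2(PPh3)2 and Et3N in THF at rt–40 °C should be followed by capture of the acylpalladium by the cis-disposed O6, giving butenolide F6 (the same structure as A3). Reduction with i-Bu2AlH (CH2Cl2, −78 → 0 °C) to the diol comes back to the route at 31.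

Step 23. The secondary allylic C3 hydroxyl may be over-oxidised to the enone, and the acetic acid released may trigger acid-induced transannular reaction, because the oxidant discriminates only kinetically between primary and secondary allylic alcohols. The fallback keeps O3 and O8 silylated during the oxidation. It sets out from 32: brief treatment with HF·pyridine/pyridine in THF at 0 °C should remove only the primary O12 silyl group to give allylic alcohol F7. MnO2 (CH2Cl2) gives enal F8, and Pinnick oxidation (NaClO2, NaH2PO4, 2-methylbut-2-ene, t-BuOH/H2O) gives acrylic acid F9. Final HF·pyridine (THF, rt) removes the O8 and O3 silyl groups, and the γ-hydroxy acid should lactonise on work-up, returning to the route at 36.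

## Further compounds

F1 | step 2 | (E)-tert-butyl[(4-iodo-3-methylbut-3-en-1-yl)oxy]dimethylsilane | CC(C)(C)[Si](C)(C)OCC/C(C)=C/I
F2 | step 2 | (E)-[4-(TBSO)-2-methylbut-1-en-1-yl]lithium | [Li]/C=C(\C)CCO[Si](C)(C)C(C)(C)C
F3 | step 18 | (1R,4R,6E,9S,10S)-4,9-bis(TBSO)-10-[3-(TBSO)prop-1-en-2-yl]-7-methylcyclodec-6-en-2-yn-1-ol (C6 epimer of 28) | C=C(CO[Si](C)(C)C(C)(C)C)[C@@H]1[C@@H](O[Si](C)(C)C(C)(C)C)C/C(C)=C/C[C@@H](O[Si](C)(C)C(C)(C)C)C#C[C@@H]1O
F4 | step 18 | 4,9-bis(TBSO)-10-[3-(TBSO)prop-1-en-2-yl]-7-methylcyclodec-6-en-2-yn-1-one (C6 ketone of 28) | C=C(CO[Si](C)(C)C(C)(C)C)[C@@H]1[C@@H](O[Si](C)(C)C(C)(C)C)C/C(C)=C/C[C@@H](O[Si](C)(C)C(C)(C)C)C#CC1=O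
F5 | step 19 | C4 triethylsilyl analogue of 30 (vinylsilane, C3 trans to C6) | C=C(CO[Si](C)(C)C(C)(C)C)[C@@H]1[C@@H](O[Si](C)(C)C(C)(C)C)C/C(C)=C/C[C@@H](O[Si](C)(C)C(C)(C)C)/C([Si](CC)(CC)CC)=C/[C@H]1O
F6 | step 20 | 6,15-butenolide of the carbocycle (O6–C15 lactone across C4=C5) | C=C(CO[Si](C)(C)C(C)(C)C)[C@@H]1[C@@H](O[Si](C)(C)C(C)(C)C)C/C(C)=C/C[C@@H](O[Si](C)(C)C(C)(C)C)C2=C[C@H]1OC2=O
F7 | step 23 | 32 with O12 free (primary allylic alcohol) | C=C(CO)[C@@H]1[C@@H](O[Si](C)(C)C(C)(C)C)C/C(C)=C/C[C@@H](O[Si](C)(C)C(C)(C)C)/C(COC(=O)CC(C)C)=C/[C@H]1OC(=O)CC(C)C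
F8 | step 23 | C12 aldehyde of F7 | C=C(C=O)[C@@H]1[C@@H](O[Si](C)(C)C(C)(C)C)C/C(C)=C/C[C@@H](O[Si](C)(C)C(C)(C)C)/C(COC(=O)CC(C)C)=C/[C@H]1OC(=O)CC(C)C
F9 | step 23 | C12 carboxylic acid of F7 | C=C(C(=O)O)[C@@H]1[C@@H](O[Si](C)(C)C(C)(C)C)C/C(C)=C/C[C@@H](O[Si](C)(C)C(C)(C)C)/C(COC(=O)CC(C)C)=C/[C@H]1OC(=O)CC(C)C
A1 | alternative 1 | ten-membered cyclodec-1-en-5-yne with free C6 carbinol (same structure as 28) | C=C(CO[Si](C)(C)C(C)(C)C)[C@@H]1[C@@H](O[Si](C)(C)C(C)(C)C)C/C(C)=C/C[C@@H](O[Si](C)(C)C(C)(C)C)C#C[C@H]1O
A2 | alternative 1 | open-chain C5 iodoalkyne with C6 aldehyde (same structure as 26) | C=C(CO[Si](C)(C)C(C)(C)C)[C@@H](C=O)[C@@H](O[Si](C)(C)C(C)(C)C)C/C(C)=C/C[C@@H](O[Si](C)(C)C(C)(C)C)C#CI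
A3 | alternative 2 | butenolide-bridged ten-membered carbocycle | O=C1O[C@@H]2C=C1[C@H](O[Si](C)(C)C(C)(C)C)C/C=C(C)/C[C@H](O[Si](C)(C)C(C)(C)C)[C@H]2C(=C)CO[Si](C)(C)C(C)(C)C
A4 | alternative 2 | eleven-membered α-methylene macrolactone (O6–C15 ester) with the C5 vinyl group on C6 | C=C[C@H]1OC(=O)C(=C)[C@H](O[Si](C)(C)C(C)(C)C)C/C=C(C)/C[C@H](O[Si](C)(C)C(C)(C)C)[C@H]1C(=C)CO[Si](C)(C)C(C)(C)C
A5 | alternative 3 | ten-membered carbocycle with free O6 and O15 (same structure as 31) | C=C(CO[Si](C)(C)C(C)(C)C)[C@@H]1[C@@H](O[Si](C)(C)C(C)(C)C)C/C(C)=C/C[C@@H](O[Si](C)(C)C(C)(C)C)/C(CO)=C/[C@H]1O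
A6 | alternative 3 | thirteen-membered diallylic ether (O linking C6 and C13, C8 trans to C13 across C7=C11) | O1C/C(CO[Si](C)(C)C(C)(C)C)=C/[C@@H](O[Si](C)(C)C(C)(C)C)C/C(C)=C/C[C@@H](O[Si](C)(C)C(C)(C)C)/C(CO)=C/C1
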